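**Retrosynthetic overview**
1. Target 20 comes from butenolide 19 by a face-selective conjugate reduction that sets C7 and C11 (all-cis lactone).
2. Bicycle 19 comes from open-chain aldehyde / Z-enol triflate 17 by one Ni/Cr-mediated alkenyl–aldehyde ring closure with in-flask lactonisation: the ten-membered carbocycle and the γ-lactone appear together, and C6 is set.
3. 17 comes from Z-enal 10 and the bis-silyl dienol ether 13 (vinylogous aldol sets C9), followed by Z-selective enol triflation and acetal hydrolysis.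
4. 10 comes from dihydropyranone 6, a temporary six-membered ring that locks the Z C1=C10 olefin (allylation of 3 sets C3, then methacrylate ring-closing metathesis); 6 is opened as a Weinreb amide, esterified with 8 and reduced.
5. Ring order: temporary dihydropyranone (made in step 4, opened in step 5), then carbocycle and butenolide in the same operation (step 13).

Assumption 1: positions use germacrane numbering (C3 acyloxy carbon, C6 lactone O–CH, C7 ring-fusion CH, C9 carbinol, C11 lactone CH(CH3), C12 lactone C=O; olefins C1=C10 Z and C4=C5 E); the SMILES is read as 3S,6R,7S,9S,11R with an (R)-2-methylbutanoate.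
Assumption 2: the (S)-BINOL–Ti(OiPr)4 catalyst in step 10 is taken to deliver the nucleophile to the Si face of the aldehyde; if the measured sense is opposite, (R)-BINOL is used and nothing else changes.

**Step 1**
Reactants: 1 2,2-dimethoxyacetaldehyde; 2 2-(triphenylphosphoranylidene)propanal
Product: 3 (2E)-4,4-dimethoxy-2-methylbut-2-enal
Conditions: CH2Cl2, 23 °C (1 used as its 60% aqueous solution)
Reagents that add atoms: none
Why: Wittig olefination with a stabilised formyl ylide gives the E enal, and the α-alkoxy aldehyde 1 reacts much faster than the conjugated product.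

**Step 2**
Reactants: 3 (2E)-4,4-dimethoxy-2-methylbut-2-enal
Product: 4 (2E,4S)-1,1-dimethoxy-3-methylhepta-2,6-dien-4-ol
Conditions: (−)-Ipc2BOMe, allylMgBr, Et2O, 0 °C; then 3, −78 °C; then NaOH, H2O2
Reagents that add atoms: allylmagnesium bromide, C=CC[Mg]Br
Why: Brown allylboration through a chair Zimmerman–Traxler transition state; the reagent derived from (+)-α-pinene adds allyl to the Si face of the enal and sets C3 as S.

**Step 3**
Reactants: 4 (2E,4S)-1,1-dimethoxy-3-methylhepta-2,6-dien-4-ol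
Product: 5 (2E,4S)-1,1-dimethoxy-3-methylhepta-2,6-dien-4-yl 2-methylprop-2-enoate
Conditions: methacryloyl chloride, Et3N, DMAP (cat.), CH2Cl2, 0 °C
Reagents that add atoms: methacryloyl chloride, CC(=C)C(=O)Cl
Why: DMAP-catalysed O-acylation of the secondary alcohol; no stereocentre is touched.

**Step 4**
Reactants: 5 (2E,4S)-1,1-dimethoxy-3-methylhepta-2,6-dien-4-yl 2-methylprop-2-enoate
Product: 6 (6S)-6-[(2E)-4,4-dimethoxybut-2-en-2-yl]-3-methyl-5,6-dihydro-2H-pyran-2-one
Conditions: second-generation Grubbs catalyst RuCl2(PCy3)(H2IMes)(=CHPh) (5 mol %), CH2Cl2 (0.01 M), 40 °C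
Reagents that add atoms: none
Why: ring-closing metathesis of the methacrylate with the terminal olefin; the six-membered ring forces the cis (Z) C1=C10 geometry, which is kept to the end.

**Step 5**
Reactants: 6 (6S)-6-[(2E)-4,4-dimethoxybut-2-en-2-yl]-3-methyl-5,6-dihydro-2H-pyran-2-one
Product: 7 (2Z,5S,6E)-5-hydroxy-N,8,8-trimethoxy-N,2,6-trimethylocta-2,6-dienamide
Conditions: MeNH(OMe)·HCl, i-PrMgCl, THF, −20 → 0 °C
Reagents that add atoms: N,O-dimethylhydroxylamine hydrochloride, CNOC.Cl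
Why: Weinreb aminolysis of the lactone by the magnesium amide (1,2-addition) opens the ring with the Z olefin intact and frees only the C3 hydroxyl.

**Step 6**
Reactants: 7 (2Z,5S,6E)-5-hydroxy-N,8,8-trimethoxy-N,2,6-trimethylocta-2,6-dienamide; 8 (2R)-2-methylbutanoic acid
Product: 9 (2E,4S,6Z)-1,1-dimethoxy-8-[methoxy(methyl)amino]-3,7-dimethyl-8-oxoocta-2,6-dien-4-yl (2R)-2-methylbutanoate
Conditions: DCC, DMAP (cat.), CH2Cl2, 0 °C
Reagents that add atoms: none
Why: Steglich esterification puts the side chain on the only free hydroxyl; low temperature and catalytic DMAP keep the α-stereocentre of 8.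

**Step 7**
Reactants: 9 (2E,4S,6Z)-1,1-dimethoxy-8-[methoxy(methyl)amino]-3,7-dimethyl-8-oxoocta-2,6-dien-4-yl (2R)-2-methylbutanoate
Product: 10 (2E,4S,6Z)-1,1-dimethoxy-3,7-dimethyl-8-oxoocta-2,6-dien-4-yl (2R)-2-methylbutanoate
Conditions: Cp2Zr(H)Cl (1.5 equiv), THF, 23 °C, 20 min
Reagents that add atoms: none
Why: Schwartz-reagent reduction of a tertiary amide stops at the aldehyde through a stable zirconated hemiaminal and leaves the ester and the trisubstituted olefins alone, so the Z enal is obtained.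

**Step 8**
Reactants: 11 methyl 2-methyl-3-oxobutanoate
Product: 12 methyl 2-methyl-3-(trimethylsilyloxy)but-2-enoate (E/Z mixture)
Conditions: TMSCl, Et3N, hexane, 23 °C
Reagents that add atoms: chlorotrimethylsilane, C[Si](C)(C)Cl
Why: O-silylation of the β-keto ester enol (silyl enol ether formation).

**Step 9**
Reactants: 12 methyl 2-methyl-3-(trimethylsilyloxy)but-2-enoate
Product: 13 1-methoxy-2-methyl-1,3-bis(trimethylsilyloxy)buta-1,3-diene
Conditions: LDA, THF, −78 °C; then TMSCl
Reagents that add atoms: chlorotrimethylsilane, C[Si](C)(C)Cl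
Why: γ-deprotonation of the vinylogous ester and O-silylation (Chan-type diene synthesis).

**Step 10**
Reactants: 10 (2E,4S,6Z)-1,1-dimethoxy-3,7-dimethyl-8-oxoocta-2,6-dien-4-yl (2R)-2-methylbutanoate; 13 1-methoxy-2-methyl-1,3-bis(trimethylsilyloxy)buta-1,3-diene
Product: 15 methyl (5S,6Z,9S,10E)-5-hydroxy-12,12-dimethoxy-2,6,10-trimethyl-9-{[(2R)-2-methylbutanoyl]oxy}-3-oxododeca-6,10-dienoate, via bis(trimethylsilyl) aldol adduct 14 (not isolated)
Conditions: Ti(OiPr)4 (10 mol %), (S)-BINOL (10 mol %), 4 Å MS, THF, −78 → 0 °C; then Bu4NF, AcOH, THF, 0 °C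
Reagents that add atoms: none
Why: catalytic enantioselective vinylogous Mukaiyama aldol; the terminal carbon of the diene attacks the Si face of the aldehyde under catalyst control (the C3 centre is too remote to interfere) and sets C9 as S.

**Step 11**
Reactants: 15 methyl (5S,6Z,9S,10E)-5-hydroxy-12,12-dimethoxy-2,6,10-trimethyl-9-{[(2R)-2-methylbutanoyl]oxy}-3-oxododeca-6,10-dienoate
Product: 16 methyl (2Z,5S,6Z,9S,10E)-5-hydroxy-12,12-dimethoxy-2,6,10-trimethyl-9-{[(2R)-2-methylbutanoyl]oxy}-3-{[(trifluoromethyl)sulfonyl]oxy}dodeca-2,6,10-trienoate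
Conditions: NaH (1.05 equiv), THF, 0 °C; then PhNTf2, 0 → 23 °C
Reagents that add atoms: N-phenylbis(trifluoromethanesulfonimide), O=S(=O)(N(c1ccccc1)S(=O)(=O)C(F)(F)F)C(F)(F)F
Why: enol triflation of the chelated sodium enolate gives the Z isomer (triflate cis to the ester); one equivalent of base deprotonates only the keto ester, and PhNTf2 does not sulfonylate the neutral secondary alcohol.

**Step 12**
Reactants: 16 (the dimethyl acetal triflate)
Product: 17 methyl (2Z,5S,6Z,9S,10E)-5-hydroxy-2,6,10-trimethyl-9-{[(2R)-2-methylbutanoyl]oxy}-12-oxo-3-{[(trifluoromethyl)sulfonyl]oxy}dodeca-2,6,10-trienoate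
Conditions: AcOH, THF, H2O (4:2:1), 23 °C
Reagents that add atoms: water, O
Why: mild acid hydrolysis of the allylic dimethyl acetal to the E enal; the enol triflate and both esters are stable to these conditions.

**Step 13**
Reactants: 17 (the hydroxy enal triflate)
Product: 19 (5S,6Z,9S,10E,11aS)-5-hydroxy-3,6,10-trimethyl-2-oxo-2,4,5,8,9,11a-hexahydrocyclodeca[b]furan-9-yl (2R)-2-methylbutanoate, via seco hydroxy ester macrocycle 18 (not isolated)
Conditions: CrCl2 (8 equiv), NiCl2 (0.1 equiv), degassed DMF (0.003 M, slow addition of 17), 23 °C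
Reagents that add atoms: none
Why: Proposed new method: zerovalent nickel inserts into the alkenyl C–OTf bond, the alkenyl group passes to trivalent chromium and adds 1,2 to the enal to close the ten-membered ring, and the C6 chromium alkoxide, which sits cis to the ester across the tetrasubstituted olefin, lactonises at once to the butenolide. The closest known reactions are Nozaki–Hiyama–Kishi macrocyclisations of alkenyl triflates and iodides onto aldehydes and the same coupling of (Z)-β-iodoacrylates, which gives butenolides directly. C6 is set by macrocyclic substrate control (Re-face addition is needed), and this is the least secure element of the route.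

**Step 14**
Reactants: 19 (the butenolide macrocycle)
Product: 20 (3R,3aS,5S,6Z,9S,10E,11aR)-5-hydroxy-3,6,10-trimethyl-2-oxo-2,3,3a,4,5,8,9,11a-octahydrocyclodeca[b]furan-9-yl (2R)-2-methylbutanoate
Conditions: NiCl2·6H2O (0.3 equiv), NaBH4 (3 equiv), MeOH/THF, −20 °C
Reagents that add atoms: none
Why: nickel boride (Ni2B, formed in the flask) conjugate reduction adds both hydrogens syn to the butenolide face opposite the C5 substituent on C6, which gives the all-cis C6/C7/C11 lactone (7S,11R); the isolated trisubstituted olefins and the esters are not reduced.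

**Compound list**
1 | 2,2-dimethoxyacetaldehyde | COC(OC)C=O | starting material
2 | 2-(triphenylphosphoranylidene)propanal | CC(C=O)=P(c1ccccc1)(c1ccccc1)c1ccccc1 | starting material
3 | (2E)-4,4-dimethoxy-2-methylbut-2-enal | O=C/C(C)=C/C(OC)OC | intermediate
4 | (2E,4S)-1,1-dimethoxy-3-methylhepta-2,6-dien-4-ol | C=CC[C@H](O)/C(C)=C/C(OC)OC | intermediate
5 | (2E,4S)-1,1-dimethoxy-3-methylhepta-2,6-dien-4-yl 2-methylprop-2-enoate | C=CC[C@H](OC(=O)C(C)=C)/C(C)=C/C(OC)OC | intermediate
6 | (6S)-6-[(2E)-4,4-dimethoxybut-2-en-2-yl]-3-methyl-5,6-dihydro-2H-pyran-2-one | CC1=CC[C@H](OC1=O)/C(C)=C/C(OC)OC | intermediate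
7 | (2Z,5S,6E)-5-hydroxy-N,8,8-trimethoxy-N,2,6-trimethylocta-2,6-dienamide | CON(C)C(=O)/C(C)=C\C[C@H](O)/C(C)=C/C(OC)OC | intermediate
8 | (2R)-2-methylbutanoic acid | CC[C@@H](C)C(=O)O | starting material
9 | (2E,4S,6Z)-1,1-dimethoxy-8-[methoxy(methyl)amino]-3,7-dimethyl-8-oxoocta-2,6-dien-4-yl (2R)-2-methylbutanoate | CC[C@@H](C)C(=O)O[C@@H](C/C=C(/C)C(=O)N(C)OC)/C(C)=C/C(OC)OC | intermediate
10 | (2E,4S,6Z)-1,1-dimethoxy-3,7-dimethyl-8-oxoocta-2,6-dien-4-yl (2R)-2-methylbutanoate | CC[C@@H](C)C(=O)O[C@@H](C/C=C(/C)C=O)/C(C)=C/C(OC)OC | intermediate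
11 | methyl 2-methyl-3-oxobutanoate | COC(=O)C(C)C(C)=O | starting material
12 | methyl 2-methyl-3-(trimethylsilyloxy)but-2-enoate (E/Z mixture) | COC(=O)C(C)=C(C)O[Si](C)(C)C | intermediate
13 | 1-methoxy-2-methyl-1,3-bis(trimethylsilyloxy)buta-1,3-diene | COC(O[Si](C)(C)C)=C(C)C(=C)O[Si](C)(C)C | intermediate
14 | methyl (5S,6Z,9S,10E)-12,12-dimethoxy-2,6,10-trimethyl-9-{[(2R)-2-methylbutanoyl]oxy}-3,5-bis[(trimethylsilyl)oxy]dodeca-2,6,10-trienoate (enol ether geometry not defined) | CC[C@@H](C)C(=O)O[C@@H](C/C=C(/C)[C@@H](O[Si](C)(C)C)CC(O[Si](C)(C)C)=C(C)C(=O)OC)/C(C)=C/C(OC)OC | intermediate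
15 | methyl (5S,6Z,9S,10E)-5-hydroxy-12,12-dimethoxy-2,6,10-trimethyl-9-{[(2R)-2-methylbutanoyl]oxy}-3-oxododeca-6,10-dienoate (C2 epimers) | CC[C@@H](C)C(=O)O[C@@H](C/C=C(/C)[C@@H](O)CC(=O)C(C)C(=O)OC)/C(C)=C/C(OC)OC | intermediate
16 | methyl (2Z,5S,6Z,9S,10E)-5-hydroxy-12,12-dimethoxy-2,6,10-trimethyl-9-{[(2R)-2-methylbutanoyl]oxy}-3-{[(trifluoromethyl)sulfonyl]oxy}dodeca-2,6,10-trienoate | CC[C@@H](C)C(=O)O[C@@H](C/C=C(/C)[C@@H](O)C/C(OS(=O)(=O)C(F)(F)F)=C(\C)C(=O)OC)/C(C)=C/C(OC)OC | intermediate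
17 | methyl (2Z,5S,6Z,9S,10E)-5-hydroxy-2,6,10-trimethyl-9-{[(2R)-2-methylbutanoyl]oxy}-12-oxo-3-{[(trifluoromethyl)sulfonyl]oxy}dodeca-2,6,10-trienoate | CC[C@@H](C)C(=O)O[C@@H](C/C=C(/C)[C@@H](O)C/C(OS(=O)(=O)C(F)(F)F)=C(\C)C(=O)OC)/C(C)=C/C=O | intermediate
18 | methyl (2Z)-2-[(2S,3E,5S,7Z,9S)-2,9-dihydroxy-4,8-dimethyl-5-{[(2R)-2-methylbutanoyl]oxy}cyclodeca-3,7-dien-1-ylidene]propanoate | CC[C@@H](C)C(=O)O[C@H]1C/C=C(/C)[C@@H](O)C/C(=C(\C)C(=O)OC)[C@@H](O)/C=C/1C | intermediate
19 | (5S,6Z,9S,10E,11aS)-5-hydroxy-3,6,10-trimethyl-2-oxo-2,4,5,8,9,11a-hexahydrocyclodeca[b]furan-9-yl (2R)-2-methylbutanoate | CC[C@@H](C)C(=O)O[C@H]1C/C=C(/C)[C@@H](O)CC2=C(C)C(=O)O[C@H]2/C=C/1C | intermediate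
20 | (3R,3aS,5S,6Z,9S,10E,11aR)-5-hydroxy-3,6,10-trimethyl-2-oxo-2,3,3a,4,5,8,9,11a-octahydrocyclodeca[b]furan-9-yl (2R)-2-methylbutanoate | CC[C@@H](C)C(=O)O[C@H]1C/C=C(/C)[C@@H](O)C[C@@H]2[C@H](/C=C/1C)OC(=O)[C@@H]2C | target

**Step count**
Total: 14 steps. Longest linear sequence: 12 steps (steps 1–7 and 10–14); steps 8–9 make diene 13.

**Steps most likely to fail, with fallbacks**

Step 13 (ring closure with lactonisation). The risks are oligomerisation at the ten-membered ring closure and the wrong C6 epimer. The fallback makes the two rings one after the other; it sets out from 4 and comes back at 19. Alcohol 4 is esterified with 8 (DCC, DMAP) to the acetal ester F1, and AcOH/THF/H2O then gives the enal ester F2. Methacrolein and 13 under the step 10 conditions give the hydroxy keto ester F3, and the step 11 conditions turn it into the Z-enol triflate F4. Intermolecular CrCl2/NiCl2 coupling of F2 with F4 in DMF, with in-flask lactonisation, gives the butenolide diene F5; its C6 epimers are separated at this acyclic stage or controlled with a chiral sulfonamide ligand on chromium. Ring-closing metathesis of F5 (second-generation Hoveyda–Grubbs catalyst RuCl2(H2IMes)(=CH-C6H4-2-OiPr), dilute toluene, 80 °C) joins C1 to C10 and returns to 19. The cis olefin is expected as the less strained isomer of this ring, but the E/Z ratio must be checked.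

Step 14 (conjugate reduction). The risks are over-reduction, allylic C–O hydrogenolysis and loss of the C11 configuration under the basic borohydride medium. The fallback separates hydride delivery from protonation; it sets out from 19 and comes back at 20. Stoichiometric [(Ph3P)CuH]6 in toluene adds hydride only to C7, anti to the C5 substituent; if the resulting enolate equilibrates, the product is the 3-epi (11-epi) lactone F6. F6 is then deprotonated with LDA (2.2 equiv, THF, −78 °C) and the enolate is quenched with 2,6-di-tert-butylphenol, which protonates C11 from the open face opposite C8 and gives 20.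

Step 10 (vinylogous aldol). The risks are poor face selectivity at C9 with the 2-methyl diene and isomerisation of the Z enal. The fallback sets C9 by a reagent-controlled ketone reduction instead; it sets out from 10 and comes back at 16. The dianion of 11 (NaH, then n-BuLi, THF) adds to 10 at −78 °C to give the C9-epimeric hydroxy keto ester F7, and the step 11 conditions give the C9-epimeric enol triflate F8. MnO2 in CH2Cl2 oxidises the allylic alcohol to the Z enone F9. Reduction with (R)-Me-CBS oxazaborolidine (20 mol %) and catecholborane in toluene at −78 °C treats the α-methyl alkenyl group as the large substituent and returns (5S)-16.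

**Further compounds**
F1 | step 13 | (2E,4S)-1,1-dimethoxy-3-methylhepta-2,6-dien-4-yl (2R)-2-methylbutanoate | CC[C@@H](C)C(=O)O[C@@H](CC=C)/C(C)=C/C(OC)OC
F2 | step 13 | (2E,4S)-3-methyl-1-oxohepta-2,6-dien-4-yl (2R)-2-methylbutanoate | CC[C@@H](C)C(=O)O[C@@H](CC=C)/C(C)=C/C=O
F3 | step 13 | methyl (5S)-5-hydroxy-2,6-dimethyl-3-oxohept-6-enoate | COC(=O)C(C)C(=O)C[C@H](O)C(C)=C
F4 | step 13 | methyl (2Z,5S)-5-hydroxy-2,6-dimethyl-3-{[(trifluoromethyl)sulfonyl]oxy}hepta-2,6-dienoate | COC(=O)/C(C)=C(OS(=O)(=O)C(F)(F)F)/C[C@H](O)C(C)=C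
F5 | step 13 | (1E,3S)-1-[(2S)-3-[(2S)-2-hydroxy-3-methylbut-3-en-1-yl]-4-methyl-5-oxo-2,5-dihydrofuran-2-yl]-2-methylhexa-1,5-dien-3-yl (2R)-2-methylbutanoate | CC[C@@H](C)C(=O)O[C@@H](CC=C)/C(C)=C/[C@@H]1OC(=O)C(C)=C1C[C@H](O)C(C)=C
F6 | step 14 | (3S,3aS,5S,6Z,9S,10E,11aR)-5-hydroxy-3,6,10-trimethyl-2-oxo-2,3,3a,4,5,8,9,11a-octahydrocyclodeca[b]furan-9-yl (2R)-2-methylbutanoate | CC[C@@H](C)C(=O)O[C@H]1C/C=C(/C)[C@@H](O)C[C@@H]2[C@H](/C=C/1C)OC(=O)[C@H]2C
F7 | step 10 | methyl (5RS,6Z,9S,10E)-5-hydroxy-12,12-dimethoxy-2,6,10-trimethyl-9-{[(2R)-2-methylbutanoyl]oxy}-3-oxododeca-6,10-dienoate | CC[C@@H](C)C(=O)O[C@@H](C/C=C(/C)C(O)CC(=O)C(C)C(=O)OC)/C(C)=C/C(OC)OC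
F8 | step 10 | methyl (2Z,5RS,6Z,9S,10E)-5-hydroxy-12,12-dimethoxy-2,6,10-trimethyl-9-{[(2R)-2-methylbutanoyl]oxy}-3-{[(trifluoromethyl)sulfonyl]oxy}dodeca-2,6,10-trienoate | CC[C@@H](C)C(=O)O[C@@H](C/C=C(/C)C(O)C/C(OS(=O)(=O)C(F)(F)F)=C(\C)C(=O)OC)/C(C)=C/C(OC)OC
F9 | step 10 | methyl (2Z,6Z,9S,10E)-12,12-dimethoxy-2,6,10-trimethyl-9-{[(2R)-2-methylbutanoyl]oxy}-5-oxo-3-{[(trifluoromethyl)sulfonyl]oxy}dodeca-2,6,10-trienoate | CC[C@@H](C)C(=O)O[C@@H](C/C=C(/C)C(=O)C/C(OS(=O)(=O)C(F)(F)F)=C(\C)C(=O)OC)/C(C)=C/C(OC)OC
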